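**Plan**
1. Retrosynthesis cuts first the two aryl–CH2 bonds of the methylene bridge (ring A C–H, a one-carbon unit, ring B C8–H). It then cuts, in the chromanone, the bonds C8a–O1 and C4a–C4 (with O1–C2) that tie pyranone ring C to benzo ring B, and last the aryl–acyl and O–CH3 bonds of ring A.
2. Enabling feature: the ether oxygen O1 and the ketone carbon C4 of ring C sit on adjacent carbons C8a and C4a of ring B. C4a is flanked by the oxygenated C5, and C8a by C8, which is still C–H before bridging. This ortho oxygen/acyl pair is what an aryne gives on inserting into the C(acyl)–O bond of a carboxylic acid.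
3. Forward, rings B and C: a symmetrical 3,5-bis(MOM-oxy)-4-methylphenol is turned into a 2-silylaryl triflate. Its aryne takes up 3-methylbut-2-enoic acid (insertion, then oxa-Michael) and gives the chromanone with the methyl group fixed at C6.
4. Ring A: 2-methylphloroglucinol is C-acylated with (2R)-2-methylbutanoyl chloride and O-methylated para to the acyl group. The halves are joined last through a Mannich base and its ortho-quinone methide.
5. Stereochemistry: the single stereocentre is taken from (2R)-2-methylbutanoic acid (chiral pool) and no later step acts on it.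

Key step: step 5

Assumption: (2R)-2-methylbutanoic acid of high enantiomeric purity is taken as a catalogue chemical; by the CIP rules the stereocentre of the target is R.

**Step 1**
Reactants: 1 2-methylresorcinol (2-methylbenzene-1,3-diol)
Product: 2 1,3-bis(methoxymethoxy)-2-methylbenzene
Conditions: MOMCl, i-Pr2NEt, CH2Cl2, 0 °C to rt
Reagents that add atoms: chloromethyl methyl ether (MOMCl), COCCl
Why: Williamson-type O-alkylation of both phenols; the MOM acetals should survive the iridium catalyst, n-BuLi and fluoride and leave later under acid too mild to open the chromanone.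

**Step 2**
Reactants: 2 1,3-bis(methoxymethoxy)-2-methylbenzene
Product: 4 3,5-bis(methoxymethoxy)-4-methylphenol, via aryl pinacol boronate 3 (not isolated)
Conditions: [Ir(OMe)(cod)]2 (cat.), 4,4'-di-tert-butyl-2,2'-bipyridine (cat.), B2pin2, THF, 80 °C; then aq. NaOH, H2O2, 0 °C to rt
Reagents that add atoms: hydrogen peroxide, OO
Why: Sterically governed iridium-catalysed C–H borylation should take the only ring C–H without an ortho substituent (para to the methyl group), and basic peroxide oxidation of the C–B bond gives the phenol without harm to the acid-labile acetals.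

**Step 3**
Reactants: 4 3,5-bis(methoxymethoxy)-4-methylphenol
Product: 5 2-bromo-3,5-bis(methoxymethoxy)-4-methylphenol
Conditions: NBS (1.0 equiv), CH2Cl2, −78 to 0 °C
Reagents that add atoms: N-bromosuccinimide, O=C1CCC(=O)N1Br
Why: Electrophilic aromatic bromination of an activated phenol whose two free ortho positions are equivalent by symmetry, so that one equivalent of NBS in the cold should give one regioisomer.

**Step 4**
Reactants: 5 2-bromo-3,5-bis(methoxymethoxy)-4-methylphenol
Product: 8 3,5-bis(methoxymethoxy)-4-methyl-2-(trimethylsilyl)phenyl trifluoromethanesulfonate, via aryl trimethylsilyl ether 6 (not isolated), via lithium 2-silylphenoxide 7 (not isolated)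
Conditions: HMDS, THF, 70 °C, then evaporation; n-BuLi, THF, −78 °C; Tf2O, −78 °C to rt
Reagents that add atoms: hexamethyldisilazane, C[Si](C)(C)N[Si](C)(C)C; trifluoromethanesulfonic anhydride, O=S(=O)(OS(=O)(=O)C(F)(F)F)C(F)(F)F
Why: O-silylation, bromine–lithium exchange and 1,3 O-to-C silyl shift (retro-Brook rearrangement) place silicon on the carbon that carried bromine, and the lithium phenoxide set free is trapped as the triflate, the standard entry to 2-(trimethylsilyl)aryl triflates.

**Step 5**
Reactants: 8 3,5-bis(methoxymethoxy)-4-methyl-2-(trimethylsilyl)phenyl trifluoromethanesulfonate; 9 3-methylbut-2-enoic acid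
Product: 12 5,7-bis(methoxymethoxy)-2,2,6-trimethylchroman-4-one, via aryne 10 (not isolated), via ortho-acylphenoxide 11 (not isolated)
Conditions: CsF, THF, 125 °C (sealed tube)
Reagents that add atoms: none
Why: Fluoride removes the silyl group and triflate leaves to give aryne 10; the carboxylate of 9 adds through oxygen to one aryne carbon, the aryl anion born on the neighbouring carbon attacks the ester carbonyl, and the strained four-membered alkoxide opens to the ortho-acylphenoxide 11, so that the aryne has inserted into the C(acyl)–O bond and the aryl–O and aryl–C(=O) bonds are made together. The closest known reaction type is the fluoride-triggered insertion of arynes into the C–O bond of carboxylic acids to give ortho-hydroxyaryl ketones, which with α,β-unsaturated acids runs on to 4-chromanones. Ring C then closes by a 6-endo-trig oxa-Michael addition of the phenoxide to the β,β-dimethyl enone, while the transient benzoxetene ring arises by 4-exo-trig attack and is not kept. No stereocentre is formed. The step needs regioselectivity in the addition to the unsymmetrical triple bond, and the two neighbours secure it: the methoxymethoxy group on the future C5, by its inductive pull and the distortion it imposes on the aryne, sends the oxygen nucleophile to the remote carbon (future C8a), flanked only by the C8–H, and leaves the carbanion beside oxygen (future C4a), where the acyl group is delivered, the more distant 7-oxygen and 6-methyl exerting only weak effects. Acyl transfer must also outrun protonation of the aryl anion, which hot THF and a slight deficit of the acid should favour.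

**Step 6**
Reactants: 12 5,7-bis(methoxymethoxy)-2,2,6-trimethylchroman-4-one
Product: 13 5,7-dihydroxy-2,2,6-trimethylchroman-4-one
Conditions: 3 M HCl, MeOH, 50 °C
Reagents that add atoms: none
Why: Acid-catalysed acetal exchange with methanol should remove both MOM groups under conditions too mild for retro-oxa-Michael opening of ring C, which would otherwise allow a Wessely–Moser-type exchange of the 6- and 8-methyl isomers.

**Step 7**
Reactants: 13 5,7-dihydroxy-2,2,6-trimethylchroman-4-one
Product: 14 8-[(dimethylamino)methyl]-5,7-dihydroxy-2,2,6-trimethylchroman-4-one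
Conditions: Me2N=CH2 I (N,N-dimethylmethyleneiminium iodide), MeCN, rt; aq. NaHCO3 work-up
Reagents that add atoms: N,N-dimethylmethyleneiminium iodide, C=[N+](C)C.[I-]
Why: Mannich aminomethylation of the phloroglucinol-type ring B at C8, its only free nuclear position (C6 carries the methyl group), under neutral conditions in which the C3 methylene beside the hydrogen-bonded ketone should not compete.

**Step 8**
Reactants: 15 (2R)-2-methylbutanoic acid; 16 2-methylphloroglucinol (2-methylbenzene-1,3,5-triol)
Product: 18 (2R)-2-methyl-1-(2,4,6-trihydroxy-3-methylphenyl)butan-1-one, via acid chloride 17 (not isolated)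
Conditions: (COCl)2, cat. DMF, CH2Cl2, 0 °C to rt; then 16, AlCl3, CH2Cl2/PhNO2, 0 °C to rt
Reagents that add atoms: none
Why: Friedel–Crafts C-acylation of the very nucleophilic triol, whose two free ring positions are equivalent by symmetry; the stereocentre is carried over from 15 and should be kept if the acid chloride is made without base and the acylation is run cold and short, so that ketene formation and enolisation are avoided.

**Step 9**
Reactants: 18 (2R)-2-methyl-1-(2,4,6-trihydroxy-3-methylphenyl)butan-1-one
Product: 19 (2R)-1-(2,6-dihydroxy-4-methoxy-3-methylphenyl)-2-methylbutan-1-one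
Conditions: Me2SO4 (1.0 equiv), K2CO3 (1.0 equiv), acetone, rt
Reagents that add atoms: dimethyl sulfate, COS(=O)(=O)OC
Why: Selective Williamson O-methylation of the most acidic, non-chelated hydroxyl para to the acyl group, the two ortho hydroxyls being held back by hydrogen bonding to the ketone; the α-stereocentre should be safe because the ketone of the phenoxide is a vinylogous carboxylate and hard to enolise.

**Step 10**
Reactants: 14 8-[(dimethylamino)methyl]-5,7-dihydroxy-2,2,6-trimethylchroman-4-one; 19 (2R)-1-(2,6-dihydroxy-4-methoxy-3-methylphenyl)-2-methylbutan-1-one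
Product: 21 (2R)-1-{3-[(5,7-dihydroxy-2,2,6-trimethyl-4-oxochroman-8-yl)methyl]-2,6-dihydroxy-4-methoxy-5-methylphenyl}-2-methylbutan-1-one (the target), via ortho-quinone methide 20 (not isolated)
Conditions: 1,4-dioxane, 100 °C, argon
Reagents that add atoms: none
Why: Thermal loss of dimethylamine from the ortho-hydroxybenzylamine gives ortho-quinone methide 20, which the only free ring carbon of 19 (between OMe and OH) should trap in a Michael-type Friedel–Crafts C-alkylation followed by rearomatisation; each half has a single nucleophilic C–H, so the unsymmetrical bridge forms at one place only and the stereocentre is not involved.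

**Compound list**
1 | 2-methylresorcinol (2-methylbenzene-1,3-diol) | Cc1c(O)cccc1O | starting material
2 | 1,3-bis(methoxymethoxy)-2-methylbenzene | COCOc1cccc(OCOC)c1C | intermediate
3 | 2-[3,5-bis(methoxymethoxy)-4-methylphenyl]-4,4,5,5-tetramethyl-1,3,2-dioxaborolane | COCOc1cc(B2OC(C)(C)C(C)(C)O2)cc(OCOC)c1C | intermediate (not isolated)
4 | 3,5-bis(methoxymethoxy)-4-methylphenol | COCOc1cc(O)cc(OCOC)c1C | intermediate
5 | 2-bromo-3,5-bis(methoxymethoxy)-4-methylphenol | COCOc1cc(O)c(Br)c(OCOC)c1C | intermediate
6 | [2-bromo-3,5-bis(methoxymethoxy)-4-methylphenoxy]trimethylsilane | COCOc1cc(O[Si](C)(C)C)c(Br)c(OCOC)c1C | intermediate (not isolated)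
7 | lithium 3,5-bis(methoxymethoxy)-4-methyl-2-(trimethylsilyl)phenolate | [Li+].COCOc1cc([O-])c([Si](C)(C)C)c(OCOC)c1C | intermediate (not isolated)
8 | 3,5-bis(methoxymethoxy)-4-methyl-2-(trimethylsilyl)phenyl trifluoromethanesulfonate | COCOc1cc(OS(=O)(=O)C(F)(F)F)c([Si](C)(C)C)c(OCOC)c1C | intermediate
9 | 3-methylbut-2-enoic acid | CC(C)=CC(=O)O | starting material
10 | 3,5-bis(methoxymethoxy)-4-methylbenzyne (1,2-didehydro-3,5-bis(methoxymethoxy)-4-methylbenzene) | COCOC1=CC#CC(OCOC)=C1C | intermediate (not isolated)
11 | 1-[6-hydroxy-2,4-bis(methoxymethoxy)-3-methylphenyl]-3-methylbut-2-en-1-one (present as its caesium phenoxide) | COCOc1cc(O)c(C(=O)C=C(C)C)c(OCOC)c1C | intermediate (not isolated)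
12 | 5,7-bis(methoxymethoxy)-2,2,6-trimethylchroman-4-one | COCOc1cc2OC(C)(C)CC(=O)c2c(OCOC)c1C | intermediate
13 | 5,7-dihydroxy-2,2,6-trimethylchroman-4-one | Cc1c(O)cc2OC(C)(C)CC(=O)c2c1O | intermediate
14 | 8-[(dimethylamino)methyl]-5,7-dihydroxy-2,2,6-trimethylchroman-4-one | CN(C)Cc1c(O)c(C)c(O)c2C(=O)CC(C)(C)Oc12 | intermediate
15 | (2R)-2-methylbutanoic acid | CC[C@@H](C)C(=O)O | starting material
16 | 2-methylphloroglucinol (2-methylbenzene-1,3,5-triol) | Cc1c(O)cc(O)cc1O | starting material
17 | (2R)-2-methylbutanoyl chloride | CC[C@@H](C)C(=O)Cl | intermediate (not isolated)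
18 | (2R)-2-methyl-1-(2,4,6-trihydroxy-3-methylphenyl)butan-1-one | CC[C@@H](C)C(=O)c1c(O)cc(O)c(C)c1O | intermediate
19 | (2R)-1-(2,6-dihydroxy-4-methoxy-3-methylphenyl)-2-methylbutan-1-one | CC[C@@H](C)C(=O)c1c(O)cc(OC)c(C)c1O | intermediate
20 | 5-hydroxy-2,2,6-trimethyl-8-methylidene-2,3-dihydro-4H-chromene-4,7(8H)-dione | C=C1C(=O)C(C)=C(O)C2=C1OC(C)(C)CC2=O | intermediate (not isolated)
21 | (2R)-1-{3-[(5,7-dihydroxy-2,2,6-trimethyl-4-oxochroman-8-yl)methyl]-2,6-dihydroxy-4-methoxy-5-methylphenyl}-2-methylbutan-1-one | CC[C@@H](C)C(=O)c1c(O)c(C)c(OC)c(Cc2c(O)c(C)c(O)c3c2OC(C)(C)CC3=O)c1O | target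

**Totals**
Total step count: 10. Longest linear sequence: 8 steps (steps 1 to 7 and step 10, from 1).

**Steps most likely to fail**

Step 5. The aryl anion may be protonated by the acid before the acyl shift (plain O-arylation), the regiocontrol of the carboxylate addition may erode, or fluoride may degrade the material at the temperature needed. The fallback sets out from 5 and comes back at 12. Phenol 5 is acylated with 3-methylbut-2-enoyl chloride (Et3N, cat. DMAP, CH2Cl2, 0 °C) to give 2-bromo-3,5-bis(methoxymethoxy)-4-methylphenyl 3-methylbut-2-enoate F1. n-BuLi in THF at −100 °C then effects bromine–lithium exchange, and the aryllithium undergoes an anionic 1,3 O-to-C acyl shift (anionic Fries rearrangement) to the lithium phenoxide of 11. This is cyclised with K2CO3 in MeOH at rt to 12. The carbanion is here made at a carbon fixed by the bromine and without a proton source, so neither protonation nor regiochemistry is at issue.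

Step 8. The stereocentre may be partly racemised through ketene formation from the acid chloride or through Lewis-acid-promoted enolisation of the product ketone. The fallback sets out from 16 (with 15) and comes back at 18. Triol 16 is protected with MOMCl and i-Pr2NEt to give 1,3,5-tris(methoxymethoxy)-2-methylbenzene F2. Acid 15 is converted with 1,1'-carbonyldiimidazole and then MeNH(OMe)·HCl in CH2Cl2 into (2R)-N-methoxy-N,2-dimethylbutanamide F3. Directed ortho-lithiation of F2 with n-BuLi in THF at 0 °C, at one of the two equivalent positions between two MOM-oxy groups, and addition of F3 at −78 °C should give (2R)-2-methyl-1-[2,4,6-tris(methoxymethoxy)-3-methylphenyl]butan-1-one F4 through a stable chelated adduct. HCl in MeOH at rt to 40 °C then frees 18. No Lewis acid and no acid chloride are involved.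

Step 10. At the temperature needed to expel dimethylamine, the quinone methide may react with itself, the methylene bridge may be scrambled by retro-Friedel–Crafts exchange into symmetrical dimers, or the liberated amine may epimerise the centre beside the ketone. The fallback reverses the roles of the halves and works at room temperature; it sets out from 19 (with 13) and comes back at 21. Ketone 19 is aminomethylated with N,N-dimethylmethyleneiminium iodide in MeCN at rt to give (2R)-1-{3-[(dimethylamino)methyl]-2,6-dihydroxy-4-methoxy-5-methylphenyl}-2-methylbutan-1-one F5. MeI in acetone converts it into the quaternary salt {2,4-dihydroxy-6-methoxy-5-methyl-3-[(2R)-2-methylbutanoyl]phenyl}methyl-trimethylammonium iodide F6. With NaHCO3 in MeCN/H2O at rt, F6 loses trimethylamine to give the ring A quinone methide (2R)-1-(2-hydroxy-4-methoxy-3-methyl-5-methylidene-6-oxocyclohexa-1,3-dien-1-yl)-2-methylbutan-1-one F7. This is trapped at C8 of 13 to give 21.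

**Further compounds**
F1 | step 5 | 2-bromo-3,5-bis(methoxymethoxy)-4-methylphenyl 3-methylbut-2-enoate | COCOc1cc(OC(=O)C=C(C)C)c(Br)c(OCOC)c1C
F2 | step 8 | 1,3,5-tris(methoxymethoxy)-2-methylbenzene | COCOc1cc(OCOC)c(C)c(OCOC)c1
F3 | step 8 | (2R)-N-methoxy-N,2-dimethylbutanamide | CC[C@@H](C)C(=O)N(C)OC
F4 | step 8 | (2R)-2-methyl-1-[2,4,6-tris(methoxymethoxy)-3-methylphenyl]butan-1-one | CC[C@@H](C)C(=O)c1c(OCOC)cc(OCOC)c(C)c1OCOC
F5 | step 10 | (2R)-1-{3-[(dimethylamino)methyl]-2,6-dihydroxy-4-methoxy-5-methylphenyl}-2-methylbutan-1-one | CC[C@@H](C)C(=O)c1c(O)c(C)c(OC)c(CN(C)C)c1O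
F6 | step 10 | {2,4-dihydroxy-6-methoxy-5-methyl-3-[(2R)-2-methylbutanoyl]phenyl}methyl-trimethylammonium iodide | CC[C@@H](C)C(=O)c1c(O)c(C)c(OC)c(C[N+](C)(C)C)c1O.[I-]
F7 | step 10 | (2R)-1-(2-hydroxy-4-methoxy-3-methyl-5-methylidene-6-oxocyclohexa-1,3-dien-1-yl)-2-methylbutan-1-one | CC[C@@H](C)C(=O)C1=C(O)C(C)=C(OC)C(=C)C1=O
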